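The cyclobutane is disconnected at the two bonds that flank its unsubstituted CH2–CH2 edge: that edge is ethylene, and the opposite edge, the ring bond between the acyloxy- and aryl-bearing carbon and the gem-dimethyl carbon, is the C=C bond of a 6-aryl-5-methyl-1,3-dioxin-4-one. One [2+2] photocycloaddition forms both bonds, the four-membered ring and the oxygenated quaternary stereocentre, under π-facial control by a menthone-derived spiro-acetal. The ring oxygen of the dioxinone becomes the ester oxygen; its lactone carbonyl is reduced to the second methyl group. The aryl group is 2,5-dimethoxyphenyl, oxidised late to a benzoquinone and annulated with 2,5-bis(trimethylsiloxy)furan to the naphthazarin.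

Key step: step 3

Remarks on the chemistry (assumptions):
- The target is drawn as one naphthazarin tautomer; the annulation product of step 10 equilibrates to this same compound.
- Ethylene is assumed to add to the enone face of 7 that is syn to the menthane CH2 (C11) and anti to the isopropyl-bearing C7.
- Descriptor changes along the route (1S in 9, 1R in 10 to 22) come only from changed substituent priorities; no bond at that carbon is broken after step 3.
- Menthone, (2Z)-2-methylbut-2-enoic anhydride, 2,5-dimethoxybenzoyl chloride and ethylene are taken as commercial.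

Step 1
Reactants: 1 tert-butyl propanoate; 2 2,5-dimethoxybenzoyl chloride
Product: 4 tert-butyl 3-(2,5-dimethoxyphenyl)-2-methyl-3-oxopropanoate, via lithium enolate 3 (not isolated)
Conditions: LiN(iPr)2 (2.1 equiv), 1 (2.1 equiv), THF, –78 °C; then 2, –78 → 0 °C; aq. NH4Cl
Reagents that add atoms: none
Why: Crossed Claisen-type C-acylation of a lithium ester enolate by an aroyl chloride, the second equivalent of enolate deprotonating the more acidic β-keto ester so that it is not acylated twice; the new stereocentre is labile and is destroyed in step 2.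

Step 2
Reactants: 4 tert-butyl 3-(2,5-dimethoxyphenyl)-2-methyl-3-oxopropanoate; 5 menthone, trans-5-methyl-2-(propan-2-yl)cyclohexan-1-one (enantiomer giving (1S,6S)-9)
Product: 7 4-(2,5-dimethoxyphenyl)-3,10-dimethyl-7-(propan-2-yl)-1,5-dioxaspiro[5.5]undec-3-en-2-one (O1 cis to isopropyl), via keto acid 6 (not isolated)
Conditions: CF3CO2H, (CF3CO)2O, 5 (excess), 0 °C → rt; chromatography to remove the other spiro epimer
Reagents that add atoms: none
Why: Acid-mediated dioxinone formation (dehydrating condensation of a β-keto acid with a ketone): the acid cleaves the tert-butyl ester, the anhydride activates the carboxyl group, and enol oxygen and carboxylate close the acetal on the menthone carbonyl; the spiro carbon forms as both epimers, which are diastereomers and separable, and epimer 7 is carried on.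

Step 3
Reactants: 7 the spiro-dioxinone; 8 ethylene
Product: 9 (1S,6S)-1-(2,5-dimethoxyphenyl)-6,5'-dimethyl-2'-(propan-2-yl)spiro[2,4-dioxabicyclo[4.2.0]octane-3,1'-cyclohexan]-5-one (cis-fused cyclobutane, aryl and methyl cis)
Conditions: hν (Pyrex, λ ≥ 300 nm), ethylene (saturated, continuous stream), CH2Cl2–acetone, –60 °C
Reagents that add atoms: none
Why: Excitation of the enone chromophore of 7 and intersystem crossing give the triplet enone, which adds ethylene to a triplet 1,4-biradical that closes after spin inversion; the ortho-methoxy and 3-methyl groups twist the arene out of conjugation and an alkoxybenzene triplet lies above the enone triplet, so the arene should not quench it. The closest known reaction type is the enone–alkene [2+2] photocycloaddition of 1,3-dioxin-4-ones (first stage of the de Mayo reaction), including its auxiliary-controlled form with menthone-derived spiro-dioxinones. The cyclobutane is closed by an intermolecular stepwise [2+2] addition across C3=C4 of 7 (one C–C bond, then recombination of the 1,4-biradical), and the six-membered ring enforces cis fusion. Both new stereocentres (C1 with aryl and oxygen, C6 with methyl) follow from the π-face on which ethylene adds: the spiro-menthane holds its CH2 arm (C11) over one face and the isopropyl-bearing arm (C7) over the other, and addition is expected on the C11 face, toward which the acetal carbon of the sofa-shaped ring is bent. Only π-facial selectivity is needed, because ethylene is symmetric (no regiochemical or exo/endo issue) and only the configuration at the oxygen-bearing carbon survives to the target.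

Step 4
Reactants: 9 the photoadduct
Product: 10 (1R,2R)-1-(2,5-dimethoxyphenyl)-2-(hydroxymethyl)-2-methylcyclobutan-1-ol (OH and CH2OH cis)
Conditions: LiAlH4, THF, 0 °C; H2O, aq. NaOH work-up
Reagents that add atoms: none
Why: Hydride reduction of the lactone with LiAlH4: acyl–oxygen cleavage releases a hemiketal that loses menthone (reduced in turn to menthol), and the aldehyde is reduced faster than the strained β-alkoxy aldehyde can open by retro-aldol reaction; neither stereocentre is touched.

Step 5
Reactants: 10 the cis diol
Product: 12 [(1R,2R)-2-(2,5-dimethoxyphenyl)-1-methyl-2-[(trimethylsilyl)oxy]cyclobutyl]methyl 4-methylbenzenesulfonate, via hydroxy tosylate 11 (not isolated)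
Conditions: TsCl, pyridine, DMAP (cat.), CH2Cl2, 0 °C; then 1-(trimethylsilyl)imidazole, rt
Reagents that add atoms: 4-methylbenzenesulfonyl chloride Cc1ccc(cc1)S(Cl)(=O)=O; 1-(trimethylsilyl)imidazole C[Si](C)(C)n1ccnc1
Why: Selective sulfonylation (tosylation) of the primary hydroxyl, then silylation of the hindered tertiary hydroxyl by a strong neutral silyl donor, which removes the alkoxide that could trigger a Grob fragmentation of the cyclobutane in step 6.

Step 6
Reactants: 12 the silyl-protected tosylate
Product: 14 (1R)-1-(2,5-dimethoxyphenyl)-2,2-dimethylcyclobutan-1-ol, via silyl ether 13 (not isolated)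
Conditions: LiEt3BH, THF, 0 → 60 °C; then K2CO3, MeOH, rt
Reagents that add atoms: none
Why: SN2 displacement of the neopentyl tosylate by hydride from the strongly nucleophilic LiEt3BH (sulfonate reduction) turns the former lactone carbon into the second methyl group, and base-catalysed methanolysis then removes the trimethylsilyl ether; the carbinol stereocentre is not involved.

Step 7
Reactants: 14 the tertiary alcohol; 15 (2Z)-2-methylbut-2-enoic anhydride (angelic anhydride)
Product: 17 (1R)-1-(2,5-dimethoxyphenyl)-2,2-dimethylcyclobutyl (2Z)-2-methylbut-2-enoate, via lithium alkoxide 16 (not isolated)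
Conditions: LiN(SiMe3)2, THF, –78 °C; then 15, –78 → 0 °C; aq. NH4Cl
Reagents that add atoms: none
Why: O-acylation of a preformed lithium alkoxide with a carboxylic anhydride at low temperature, without acid or nucleophilic catalyst, so the (Z)-alkene should not isomerise to the tiglate; the C–O bond at the stereocentre is not broken, so configuration is retained.

Step 8
Reactants: 17 the aryl angelate
Product: 18 (1R)-1-(3,6-dioxocyclohexa-1,4-dien-1-yl)-2,2-dimethylcyclobutyl (2Z)-2-methylbut-2-enoate
Conditions: (NH4)2Ce(NO3)6, MeCN–H2O, 0 °C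
Reagents that add atoms: water O
Why: Oxidative demethylation of a 1,4-dimethoxyarene to the 1,4-benzoquinone by tetravalent cerium (two one-electron oxidations with attack of water and loss of methanol), brief and cold enough to spare the enoate and the tertiary ester.

Step 9
Reactants: 19 succinic anhydride
Product: 20 2,5-bis(trimethylsiloxy)furan
Conditions: Me3SiCl, Et3N, ZnCl2 (cat.), MeCN, rt; distillation
Reagents that add atoms: chlorotrimethylsilane C[Si](C)(C)Cl
Why: Double O-silylation of the bis-enol form of the cyclic anhydride (silyl ketene acetal formation) gives the electron-rich aromatic furan.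

Step 10
Reactants: 18 the quinone; 20 2,5-bis(trimethylsiloxy)furan
Product: 22 (1R)-1-(5,8-dihydroxy-1,4-dioxo-1,4-dihydronaphthalen-2-yl)-2,2-dimethylcyclobutyl (2Z)-2-methylbut-2-enoate, via oxanorbornene cycloadduct 21 (not isolated)
Conditions: CH2Cl2, –20 °C → rt; then silica gel
Reagents that add atoms: none
Why: Diels–Alder reaction of the bis(siloxy)furan with the unsubstituted C=C bond of the quinone (the other is blocked by the quaternary cyclobutyl group), then opening of the oxygen bridge with loss of hexamethyldisiloxane to a 4a,8a-dihydro-tetraone that enolises to the naphthazarin; the remote stereocentre is untouched and naphthazarin tautomerism makes the orientation of the annulation irrelevant.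

Compound list
1 | tert-butyl propanoate | CCC(=O)OC(C)(C)C | starting material
2 | 2,5-dimethoxybenzoyl chloride | COc1ccc(OC)c(c1)C(Cl)=O | starting material
3 | lithium (Z)-1-tert-butoxyprop-1-en-1-olate (enolate of 1) | [Li+].C/C=C(\OC(C)(C)C)[O-] | intermediate
4 | tert-butyl 3-(2,5-dimethoxyphenyl)-2-methyl-3-oxopropanoate (racemic, labile centre) | COc1ccc(OC)c(c1)C(=O)C(C)C(=O)OC(C)(C)C | intermediate
5 | menthone, trans-5-methyl-2-(propan-2-yl)cyclohexan-1-one (hand of menthone not drawn in 5, 7 or 9) | CC(C)C1CCC(C)CC1=O | starting material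
6 | 3-(2,5-dimethoxyphenyl)-2-methyl-3-oxopropanoic acid | COc1ccc(OC)c(c1)C(=O)C(C)C(O)=O | intermediate
7 | 4-(2,5-dimethoxyphenyl)-3,10-dimethyl-7-(propan-2-yl)-1,5-dioxaspiro[5.5]undec-3-en-2-one (O1 cis to isopropyl) | CC(C)C1CCC(C)CC12OC(=O)C(C)=C(c3cc(OC)ccc3OC)O2 | intermediate
8 | ethylene | C=C | starting material
9 | (1S,6S)-1-(2,5-dimethoxyphenyl)-6,5'-dimethyl-2'-(propan-2-yl)spiro[2,4-dioxabicyclo[4.2.0]octane-3,1'-cyclohexan]-5-one | CC(C)C1CCC(C)CC12OC(=O)[C@@]3(C)CC[C@@]3(c4cc(OC)ccc4OC)O2 | intermediate
10 | (1R,2R)-1-(2,5-dimethoxyphenyl)-2-(hydroxymethyl)-2-methylcyclobutan-1-ol | O[C@]1(c2cc(OC)ccc2OC)CC[C@]1(C)CO | intermediate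
11 | [(1R,2R)-2-(2,5-dimethoxyphenyl)-2-hydroxy-1-methylcyclobutyl]methyl 4-methylbenzenesulfonate | O[C@]1(c2cc(OC)ccc2OC)CC[C@]1(C)COS(=O)(=O)c3ccc(C)cc3 | intermediate
12 | [(1R,2R)-2-(2,5-dimethoxyphenyl)-1-methyl-2-[(trimethylsilyl)oxy]cyclobutyl]methyl 4-methylbenzenesulfonate | C[Si](C)(C)O[C@]1(c2cc(OC)ccc2OC)CC[C@]1(C)COS(=O)(=O)c3ccc(C)cc3 | intermediate
13 | [(1R)-1-(2,5-dimethoxyphenyl)-2,2-dimethylcyclobutoxy](trimethyl)silane | C[Si](C)(C)O[C@]1(c2cc(OC)ccc2OC)CCC1(C)C | intermediate
14 | (1R)-1-(2,5-dimethoxyphenyl)-2,2-dimethylcyclobutan-1-ol | O[C@]1(c2cc(OC)ccc2OC)CCC1(C)C | intermediate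
15 | (2Z)-2-methylbut-2-enoic anhydride (angelic anhydride) | C/C=C(/C)C(=O)OC(=O)/C(C)=C\C | starting material
16 | lithium (1R)-1-(2,5-dimethoxyphenyl)-2,2-dimethylcyclobutan-1-olate | [Li+].[O-][C@]1(c2cc(OC)ccc2OC)CCC1(C)C | intermediate
17 | (1R)-1-(2,5-dimethoxyphenyl)-2,2-dimethylcyclobutyl (2Z)-2-methylbut-2-enoate | C/C=C(/C)C(=O)O[C@]1(c2cc(OC)ccc2OC)CCC1(C)C | intermediate
18 | (1R)-1-(3,6-dioxocyclohexa-1,4-dien-1-yl)-2,2-dimethylcyclobutyl (2Z)-2-methylbut-2-enoate | C/C=C(/C)C(=O)O[C@]1(C2=CC(=O)C=CC2=O)CCC1(C)C | intermediate
19 | succinic anhydride | O=C1CCC(=O)O1 | starting material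
20 | 2,5-bis(trimethylsiloxy)furan | C[Si](C)(C)Oc1ccc(O[Si](C)(C)C)o1 | intermediate
21 | (1R)-1-[1,4-dioxo-5,8-bis(trimethylsilyloxy)-1,4,4a,5,8,8a-hexahydro-5,8-epoxynaphthalen-2-yl]-2,2-dimethylcyclobutyl (2Z)-2-methylbut-2-enoate (ring-fusion centres undefined) | C/C=C(/C)C(=O)O[C@]1(C2=CC(=O)C3C(C2=O)C4(O[Si](C)(C)C)C=CC3(O[Si](C)(C)C)O4)CCC1(C)C | intermediate
22 | (1R)-1-(5,8-dihydroxy-1,4-dioxo-1,4-dihydronaphthalen-2-yl)-2,2-dimethylcyclobutyl (2Z)-2-methylbut-2-enoate | C/C=C(/C)C(=O)O[C@]1(C2=CC(=O)c3c(O)ccc(O)c3C2=O)CCC1(C)C | target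

Total step count: 10. Longest linear sequence: 9 steps (steps 1 to 8, then 10); step 9 is a one-step side branch.

Steps most likely to fail

Step 3 (key step). The triplet enone may be deactivated by the neighbouring arene (energy or charge transfer) faster than it captures ethylene, or the π-facial selectivity exerted by the spiro-menthane may be low. Fallback: a thermal [2+2] with the stereocentre set afterwards by reagent control, setting out from ethylene 8 and returning at alcohol 14.
- Ethylene 8 is added to the tetramethylketeniminium salt generated from 1-chloro-N,N,2-trimethylprop-1-en-1-amine and AgBF4 in CH2Cl2. This keteniminium–alkene [2+2] cycloaddition forms the same two ring bonds and gives N-(2,2-dimethylcyclobutylidene)-N-methylmethanaminium tetrafluoroborate F1.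
- Aqueous work-up hydrolyses it to 2,2-dimethylcyclobutan-1-one F2.
- LiN(iPr)2 and then PhNTf2 give 4,4-dimethylcyclobut-1-en-1-yl trifluoromethanesulfonate F3.
- Suzuki coupling with (2,5-dimethoxyphenyl)boronic acid (Pd(PPh3)4, zerovalent palladium, K3PO4, dioxane–water) gives 1-(2,5-dimethoxyphenyl)-4,4-dimethylcyclobut-1-ene F4.
- Shi epoxidation with the D-fructose-derived ketone and KHSO5 at buffered pH gives (1R,4R)-1-(2,5-dimethoxyphenyl)-2,2-dimethyl-5-oxabicyclo[2.1.0]pentane F5. The face is assigned by analogy with 1-phenylcyclohexene, which gives the (R,R)-oxide.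
- LiEt3BH opens the epoxide at the less substituted carbon to give 14.

Step 6. Hydride displacement at the doubly β-branched neopentyl carbon may be slow, with competing attack at sulfur, or loss of the silyl ether followed by Grob fragmentation of the ring. Fallback: C–S hydrogenolysis in place of hydride displacement, setting out from diol 10 and returning at alcohol 14. The primary hydroxyl of 10 is converted under neutral conditions (PhSSPh, Bu3P, pyridine, 60 °C) into (1S,2S)-1-(2,5-dimethoxyphenyl)-2-methyl-2-[(phenylsulfanyl)methyl]cyclobutan-1-ol F6 (descriptors change formally because of sulfur). Acetone-deactivated Raney nickel (Ni) in EtOH at rt then cleaves the C–S bond to give 14. No alkoxide is formed at any point.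

Step 7. Acylation of the shielded tertiary alkoxide may be sluggish, and forcing conditions could isomerise the angeloyl unit to the tigloyl unit. Fallback: build the (Z)-alkene after the ester bond, setting out from alcohol 14 and returning at angelate 17. Alcohol 14 is esterified with 2-[bis(2,2,2-trifluoroethoxy)phosphoryl]propanoic acid and DCC in CH2Cl2, where acylation runs through a small, highly electrophilic phosphonoketene. This gives (1R)-1-(2,5-dimethoxyphenyl)-2,2-dimethylcyclobutyl 2-[bis(2,2,2-trifluoroethoxy)phosphoryl]propanoate F7 (mixture at the phosphonate-bearing carbon). A Still–Gennari olefination with acetaldehyde (KN(SiMe3)2, 18-crown-6, THF, –78 °C) then gives 17 with the Z geometry.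

Further compounds
F1 | step 3 | N-(2,2-dimethylcyclobutylidene)-N-methylmethanaminium tetrafluoroborate | C[N+](C)=C1CCC1(C)C.F[B-](F)(F)F
F2 | step 3 | 2,2-dimethylcyclobutan-1-one | CC1(C)CCC1=O
F3 | step 3 | 4,4-dimethylcyclobut-1-en-1-yl trifluoromethanesulfonate | CC1(C)CC=C1OS(=O)(=O)C(F)(F)F
F4 | step 3 | 1-(2,5-dimethoxyphenyl)-4,4-dimethylcyclobut-1-ene | COc1ccc(OC)c(c1)C1=CCC1(C)C
F5 | step 3 | (1R,4R)-1-(2,5-dimethoxyphenyl)-2,2-dimethyl-5-oxabicyclo[2.1.0]pentane | CC1(C)C[C@H]2O[C@@]12c3cc(OC)ccc3OC
F6 | step 6 | (1S,2S)-1-(2,5-dimethoxyphenyl)-2-methyl-2-[(phenylsulfanyl)methyl]cyclobutan-1-ol | O[C@]1(c2cc(OC)ccc2OC)CC[C@]1(C)CSc3ccccc3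
F7 | step 7 | (1R)-1-(2,5-dimethoxyphenyl)-2,2-dimethylcyclobutyl 2-[bis(2,2,2-trifluoroethoxy)phosphoryl]propanoate | CC(C(=O)O[C@]1(c2cc(OC)ccc2OC)CCC1(C)C)P(=O)(OCC(F)(F)F)OCC(F)(F)F
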